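The earlier runs and the new flask come from a simulation with made-up constants.

Read the two products as one split, not as two yields. Assume each substrate is used in proportion to its own amount, while both share reagent and catalyst. The fractions left of each charge then give s:

s = ln(left-handed substrate left) / ln(right-handed substrate left)

| setting | north-east | north | south-west | ochre | green |
|---|---|---|---|---|---|
| left-handed substrate | 10 mM | 10 mM | 20 mM | 10 mM | 10 mM |
| right-handed substrate | 10 mM | 10 mM | 20 mM | 10 mM | 10 mM |
| solid reagent | 0.80 equiv | 1.8 equiv | 1.2 equiv | 1.20 equiv | 1.20 equiv |
| catalyst | 1.3 mol% | 1.3 mol% | 1.3 mol% | 1.3 mol% | 1.3 mol% |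
| added ligand | 0.54 mM | 0.54 mM | 0.54 mM | 0.54 mM | 0.54 mM |
| remark | run made earlier | run made earlier | run made earlier |  |  |
| time |  |  |  | 1.5 h | 6.0 h |

| run | time / min | left-handed product / % | right-handed product / % |
|---|---|---|---|
| north-east | 5.00 | 1 | 4 |
| north-east | 15.0 | 1 | 1 |
| north-east | 25.0 | 5 | 0 |
| north-east | 40.0 | 6 | 4 |
| north-east | 50.0 | 8 | 3 |
| north-east | 80.0 | 9 | 5 |
| north-east | 90.0 | 7 | 5 |
| north | 12.0 | 5 | 0 |
| north | 25.0 | 6 | 2 |
| north | 40.0 | 10 | 0 |
| north | 50.0 | 10 | 5 |
| north | 60.0 | 15 | 0 |
| north | 80.0 | 17 | 4 |
| north | 90.0 | 19 | 6 |
| south-west | 8.00 | 3 | 0 |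
| south-west | 25.0 | 14 | 4 |
| south-west | 40.0 | 12 | 4 |
| south-west | 60.0 | 24 | 10 |
| south-west | 90.0 | 25 | 6 |

(standard deviation of a reading: 2 percentage points)

- catalyst is single-handed; left-handed substrate and right-handed substrate are mirror images of each other, charged as a racemate, each of them at the stated concentration
- solid, in amounts per volume of the solution: solid reagent
- at the start none of the solid reagent is in solution
- an excess is the difference of the two amounts in percent of their sum
- an excess is below zero if the other one leads

- which of the two ends with the higher excess of left-handed product over right-handed product in the product ("neither" if they lie within 2 percentage points) (ochre / green / neither)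
- excess of left-handed product over right-handed product in the product at the end, ochre
- excess of left-handed product over right-handed product in the product at the end, green

Which number must you know well? The last two readings of each run average 6.00 % right-handed product, so x, the fraction of right-handed substrate left, reads 88.0 % on average over these runs. The excess follows from x and s:

excess = (x − x^s) / (2 − x − x^s)

Try s = 3, which gives 45.3 %. Halving the consumption gives 47.7 %. Raising s to 4 gives 53.9 %. So consumption moves the excess less than s does, and s is the number to pin down.

The same readings average 16.8 % left-handed product: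

s = 3.21

This s is a reading and carries the scatter of the readings: the selectivity factor, the ratio of the two substrates' rate constants. The south-west run has the equivalents of solid reagent of ochre, at another substrate concentration. Its products total 34.0 % at 60.0 min and 31.0 % at 90.0 min, so I take ochre as stopped by its end, and green as adding nothing. My reckoning is 47.4 % for both, so by it neither leads.

The forecast differs: ochre, with 50 % for ochre and 32 % for green, since “solid depletion and left-substrate consumption slow the left-handed route”.

The flasks give neither: 49.0 % in ochre and 49.0 % in green.

    partner → decomposed reagent (k = 0.00110 s⁻¹)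
    partner + catalyst + left-handed substrate → catalyst + left-handed product (k = 700 M⁻² s⁻¹)
    partner + catalyst + right-handed substrate → catalyst + right-handed product (k = 220 M⁻² s⁻¹)
    solid reagent ⇌ partner, rate k4*(cs4 - [partner]) while solid is left; crystals form when [partner] > cs4 (solubility = 8.70 mM, k = 0.00120 s⁻¹)
    catalyst + added ligand ⇌ idle complex (K = 4300 M⁻¹, k = 97.0 M⁻¹ s⁻¹)

Ochre keeps 92 % of its right-handed substrate, and 77.5 % is what s gives for the left-handed against 78 % found. Now charge green with 4.80 equiv of solid reagent, other charges and the time held. That neighbour keeps 71 % of its right-handed substrate, so s gives 33.6 % of the left-handed, and 34 % is found. The reckoned excess is 39.2 %, and the neighbour gives 39.3 %.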